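The earlier runs and the new flask come from a simulation on assumed constants, and the scatter is random.

Late in the birch run, between 20 min and 45 min, target rose by a factor of 5.15, from 0.0104 M to 0.0536 M, and a steady rate does not give that shape.

| flask | starting material | partner | free catalyst | time |
|---|---|---|---|---|
| birch | 0.120 M | 0.360 M | 0.0120 M |  |
| oak | 0.0480 M | 0.288 M | 0.0120 M |  |
| maple | 0.120 M | 0.360 M | 0.0180 M |  |
| ash | 0.480 M | 0.360 M | 0.0120 M | 45 min |

| birch run: time / min | birch run: [target] / M | oak run: time / min | oak run: [target] / M | maple run: time / min | maple run: [target] / M |
|---|---|---|---|---|---|
| 1.8 | 0.0017 | 1.8 | 0.0014 | 1.8 | 1 × 10⁻⁴ |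
| 4.0 | 0 | 4.0 | 0.0021 | 4.0 | 0 |
| 9.0 | 0 | 9.0 | 0 | 9.0 | 0.0040 |
| 20 | 0.0104 | 20 | 0.0036 | 20 | 0.0128 |
| 45 | 0.0536 | 45 | 0.0088 | 45 | 0.0609 |

(readings scatter by 0.002 M)

- order of the initial rate in [free catalyst], near the charge of the birch run, the rate being that where two percent of its starting material are target
- the oak run starts with 0.0720 M less of starting material and of partner than the birch run, and with no target. Compared where both hold the same amount of starting material, once fifteen percent of what the oak run was charged with has turned into target, is the oak run faster, slower or alike (within a tenth)?
- target in the ash run at 45 min, as a share of the starting material charged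

- Overall: starting material + partner -> target, with free catalyst as catalyst.
- Constant volume, constant temperature.
- "The second partner" is partner.
- An order is taken over about fifteen percent of the charge, up and down.

I built the flask one process at a time, writing S, R and P for starting material, partner and target. First I took the main step, a steady rate proportional to S·R. Scaling the oak reading at 45 min by the charges gave the ash run 0.00244 M min⁻¹, so 22.9 % of its starting material at 45 min.

Then I let target help its own making, at a rate κ·S·R·P, so that P doubles every ln(2)/(κ·S·R). From the birch rise I read 1.52 M⁻² min⁻¹ for the growth rate of ln P divided by the charged S·R, the assist constant κ, a reading that carries a scatter of 0.002 M on a point of 0.0104 M. At the ash charge this gave 0.262 min⁻¹, a doubling time of 2.65 min. That doubling time belongs to the charge, and S·R falls as target forms, so I integrated κ·S·R·P with both falling, from the 0.00932 M of target that steady rate and assist together give after one doubling time. My estimate for the ash run put 0.240 M of target at about 23.7 min, before 45 min.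

Last came the stop. Partner is the limiting reagent in the ash run, with 0.360 M against 0.480 M of starting material, so the ceiling is 75.0 %. At 0.240 M of target, 0.120 M of partner remained, with a lifetime 1/(κ·S·P) of 11.4 min. Running that lifetime to 45 min left 0.0186 M of partner, so I reckoned 71.1 %.

For the catalyst, I read an order of 0.315 from the maple and birch readings at 45 min. For the comparison at equal starting material, the oak run holds 0.00720 M of target against 0.0792 M in the birch run, so its assisted rate is 0.0909 of the birch one and I expected it to be slower.

The forecast gave 0.3, slower and 68 %, below my reckoning for the ash run, with the ground “Partner is limiting, capping the yield at 75%”.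

The ash run gave 70.6 % at 45 min, the order in free catalyst came to 0.32, and the oak run was slower, at 0.18 of the birch rate at equal starting material.

    2 active catalyst ⇌ catalyst dimer, settled at all times (165.0 M⁻¹)
    active catalyst + starting material + partner → target + active catalyst (4.320 M⁻² min⁻¹)
    starting material + partner + target → 2 target (1.602 M⁻² min⁻¹)
    free catalyst + partner → active catalyst + partner (0.07980 M⁻¹ min⁻¹)

That yield is 0.339 M of target, which leaves 0.0211 M of partner, and κ puts the lifetime of that partner at 13.8 min. At the oak charge κ gives a doubling time of 33.0 min, and the oak run took 32.4 min to go from 0.0120 M to 0.0240 M of target.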